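Readings and results were computed from invented constants; noise was put on by code.

1. In the alpha run, and so in Sunday's flask, 0.0650 M of reagent cannot serve 0.050 M of starting material and 0.0250 M of second substrate at one each, since I assume the two ask for 0.0750 M.

| setting | alpha | zeta | Sunday's | Wednesday's | Thursday's | Tuesday's |
|---|---|---|---|---|---|---|
| starting material | 0.050 M | 0.050 M | 0.050 M | 0.050 M (fed, over 2.0 h) | 0.050 M | 0.050 M (fed, over 30 min) |
| reagent | 0.065 M | 0.13 M | 0.0650 M | 0.0650 M | 0.0650 M (fed, over 2.0 h) | 0.0650 M |
| second substrate | 0.025 M | 0.025 M | 0.0250 M | 0.0250 M | 0.0250 M | 0.0250 M |
| free catalyst | 5.5 mM | 5.5 mM | 5.5 mM | 5.5 mM | 5.5 mM | 5.5 mM |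
| impurity | 1.3 mM | 1.3 mM | 1.3 mM | 1.3 mM | 1.3 mM | 1.3 mM |
| remark | run made earlier | run made earlier | everything together at the start | all else is in the flask from the start; the feed brings no volume worth counting | all else is in the flask from the start; the feed brings no volume worth counting | all else is in the flask from the start; the feed brings no volume worth counting |
| time |  |  | 5.0 h | 5.0 h | 5.0 h | 5.0 h |

alpha run (percent of the starting material charged)

| time / h | target / % |
|---|---|
| 0.833 | 61 |
| 1.50 | 56 |
| 2.50 | 60 |
| 3.00 | 54 |
| 4.00 | 57 |
| 5.00 | 59 |

zeta run (percent of the starting material charged)

| time / min | target / % |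
|---|---|
| 8.00 | 80 |
| 12.0 | 86 |
| 20.0 | 87 |
| 30.0 | 86 |
| 50.0 | 86 |
| 90.0 | 89 |

(standard deviation of a reading: 1.5 percentage points)

- which flask leads in amount of target, in percent of the starting material charged ("all alike" within 1.5 percentage points) (Sunday's / Wednesday's / Thursday's / Tuesday's / all alike)
- how much target is there at the end, in percent of the starting material charged: Sunday's
- how much target is there at the end, in percent of the starting material charged: Wednesday's
- how much target is there at the end, in percent of the starting material charged: Thursday's
- how much target is there at the end, in percent of the starting material charged: Tuesday's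

- the numbers in the tables scatter by 1.5 percentage points (one standard deviation)

2. I name the reagent ceiling the share of the starting material that reagent can serve once second substrate has taken its fill; it is 80.0%, and in this reckoning reagent is the limiting reagent.

3. The zeta run reads 80% at 8.00 min, a mean of about 0.100 min⁻¹ over those minutes as a fraction of the charge, not a starting rate.

4. Alpha has 0.500 of that reagent, so if the rate follows reagent, alpha's mean over its first stretch is near 0.0500 min⁻¹.

5. In my reckoning two things slow it: reagent runs down towards the ceiling, and starting material runs down with it, to a shortfall of 20.0% of its charge.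

6. At that mean rate the ceiling takes 16.0 min, and alpha already reads flat at 0.833 h.

7. Alpha's last reading, 59%, stands 21 percentage points below the ceiling, close to the shortfall of 20.0%. I therefore reckon that each unserved starting material costs one target, giving 60.0% for Sunday's.

8. Feeding leaves the ceiling unchanged, so I expect the fed flasks near that figure, less whatever reagent stays unused.

9. The forecast gives 58% for Sunday's, 4% for Wednesday's, 5% for Thursday's and 16% for Tuesday's, with Sunday's ahead, on the ground that “the catalyst is probably dying on a clock that doesn't depend on reagent”. For the fed flasks, my reckoning differs.

    starting material + reagent + free catalyst → free catalyst + target (k = 770 M⁻² min⁻¹)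
    second substrate + reagent + free catalyst → free catalyst + second product (k = 850 M⁻² min⁻¹)
    starting material + target → side product (k = 0.750 M⁻¹ min⁻¹)
    free catalyst + impurity → spent catalyst (k = 580 M⁻¹ min⁻¹)

Sunday's ends at 57.4%, ahead of Tuesday's 49.8%, Wednesday's 48.9% and Thursday's 35.7%. In Sunday's, the step making target has 99.9% of its turnover behind it after 2.50 h, while starting material with target into side product has 70% behind it after 0.500 h. Thursday's keeps 9.4% of its reagent, so the ceiling lowered by that amount gives 35.6% against its 35.7%. The neighbour with 0.085 M of starting material used 0.0165 M of reagent on second product, so the same reckoning gives 14.1% against its 14.8%.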